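**Labels used throughout.** C-1 is the stereocentre, C-2 and C-3 are the two CH2 groups of the chain. Ring A is the 4-methoxyphenyl group on C-1, ring B the 4-hydroxy-2-methoxyphenyl group on C-3, ring C the 2,6-dimethoxyphenyl group on C-1, and ring D the 4-hydroxyphenyl group at the far end of the ethene bridge.

## Analysis of the target

The target is an open-chain 1,1,3-triarylpropane: C-1 carries ring A and ring C, C-3 carries ring B, and the carbon of ring C para to C-1 is joined through an (E)-ethene bridge to ring D. There is one stereocentre, C-1, an (S)-configured diarylmethine. Nothing in the molecule can relay chirality to it, so its configuration must come from a reagent or catalyst. A method that has to tell ring A from ring C at a preformed sp2 or radical centre is weak, whereas adding one ring (or its surrogate) to a prochiral C=C is strong. The sensitive groups are the (E)-stilbene (light, acid, electrophilic halogen, hydrogenation), the two free phenols of rings B and D, and four electron-rich arenes that invite Friedel–Crafts side reactions. The main difficulty is ring C: it is 1,2,3,5-tetrasubstituted and C-1 sits between its two methoxy groups, the most crowded position, where direct electrophilic alkylation of a 3,5-dimethoxyaryl unit would have to compete with the less hindered positions. In addition, two phenols must end up free while four other oxygens are methyl ethers. The strategy rests on the ipso carbon of ring C: it lies between two oxygen-bearing ring carbons and para to the styryl-bearing carbon. This is the pattern of a cyclohexane-1,3-dione, whose carbon between the carbonyl groups is its only nucleophilic carbon and whose C-5 can carry an ester as a latent styryl group. C-1, C-2 and C-3 then map onto the β-carbon, α-carbon and carbonyl carbon of a cinnamaldehyde bearing ring A.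

## Retrosynthetic reasoning

**18 to 17.** The phenols of rings B and D are unmasked last. Both are carried as the same bulky silyl ether, so one mild fluoride treatment finishes the synthesis without exposing the stilbene to acid or hydrogen and without touching the methyl ethers.

**17 to 14 and 16.** The C=C bond between ring C and ring D is cut to the ring C aldehyde 14 and the benzylic phosphonate 16 (from 15 by silylation). It is cut here, and formed late, because the stilbene would not survive the halogen-mediated aromatisation or the ionic hydrogenation used earlier. The forward olefination has to give the (E)-alkene.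

**14 to 13 to 12.** The aldehyde carbon of 14 is the ester carbon carried unchanged from the dione. A two-stage redox adjustment (ester to alcohol to aldehyde) is placed after all organometallic and acidic steps, during which the ester is the least vulnerable form of this carbon.

**12 to 11 to 7 and 10.** The C-3–ring B bond is cut because C-3 is at the aldehyde oxidation level in 7. An aryl nucleophile 10, made from bromide 9 (from 8), fixes the substitution pattern of ring B by the position of the halogen, so no regiochemical question arises. The benzylic hydroxyl of 11, next to an electron-rich ring, is then removed by ionic hydrogenation.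

**7 to 6.** The two ring C methyl ethers are disconnected to the phenols, one of which is tied to C-3 as a lactol in 6. Because ring C is symmetric, both oxygens receive the same group and never need to be told apart. The forward alkylation must open the lactol through its phenoxide and release the aldehyde.

**6 to 5 to 4.** Ring C is taken back by one oxidation level to the enol ether of a cyclohexane-1,3-dione. The forward step is an oxidative aromatisation, eased by the ring ester, which acidifies the hydrogen that is lost. The lactol passes through its methyl acetal 5, which protects the aldehyde during the oxidation.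

**4 to 3 to 1 and 2.** The key cut is the bond from C-1 to the ipso carbon of ring C. In the dione oxidation state that carbon is a soft nucleophile and C-1 is the electrophilic β-carbon of enal 2. An asymmetric conjugate addition under chiral secondary-amine catalysis forms the bond and the stereocentre, and the adduct 3 closes to lactol 4. Both 1 and 2 are purchased, so the risk of the route sits in this first step.

## Alternatives that were turned down

**Alternative 1:** The C-2–C-3 and C-1–ring A bonds are cut together, giving three pieces: a ring C styrene with its vinyl group between the two methoxy groups, a ring B α-bromo arylacetate, and the boronic acid of ring A.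
- Forward key step: under a monovalent copper salt with a chiral bis(oxazoline), the ester-stabilised radical adds to the styrene terminus. The benzylic radical at C-1 is captured by an aryl–copper species, and reductive elimination from trivalent copper forms the C-1–ring A bond, giving the triarylbutanoate A1.
- For: it is the most convergent plan. Three rings are joined in one step, C-1 is set directly, and a bromide on ring C allows a late Heck coupling for ring D, a shorter endgame than ester to aldehyde to olefin.
- Against: the C-1 radical is flanked by two ortho methoxy groups. Ring C is twisted out of conjugation, and both the capture at a ligated copper centre and the reductive elimination must occur at a far more crowded benzylic position than the unhindered styrenes this reaction class relies on. The secondary, doubly stabilised radical adds slowly to an electron-rich styrene and can dimerise. A1 also carries an ester on C-3 that the target lacks, so hydrolysis and a radical protodecarboxylation are needed, and the aryl bromide must survive copper and boronic acid.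
- Comparison: Alternative 1 is stronger on convergence. The chosen route offers a stereo-defining step at an unhindered sp2 carbon under a well-understood shielding model, no traceless group to remove, and purchased substrates.

**Alternative 2:** The C-1–C-2 bond is cut together with a temporary O–C-3 bond from a ring C phenol oxygen. The propane chain is folded into a 2,4-diarylchroman that is later opened by reductive cleavage of the benzylic O–C-3 bond.
- Forward key step: a chiral BINOL-derived phosphoric acid ionises a racemic ortho-hydroxybenzhydrol, which already carries rings A and C, to an ortho-quinone methide. [4+2] cycloaddition with an ortho-hydroxystyrene of ring B gives the cis-chroman A2.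
- For: it is enantioconvergent and catalytic, forms two bonds and a ring, and both enantiomers of the carbinol pass through one planar intermediate.
- Against: ring C must be made already desymmetrised (one free OH, one OMe, bromine para), which costs several steps of regioselective arene chemistry. The methoxy group next to the exocyclic carbon crowds the quinone methide and affects its geometry, on which face selection depends. A stereocentre at C-3 is made only to be destroyed, and the ring opening must spare the aryl bromide, which excludes hydrogenolysis.
- Comparison: on enantioconvergence and bonds per step Alternative 2 is as strong or stronger. The chosen strategy offers key-step substrates that need no preparation and, since both ring C oxygens emerge together from a symmetric dione, never requires them to be differentiated.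

**Alternative 3:** The C-1–ring A, C-1–C-2 and O–C-3 bonds are cut in one operation.
- Forward key step: the Grignard reagent of ring A adds to an O-Boc salicylaldehyde of ring C. Boc transfer and elimination give an ortho-quinone methide, which a vinyl ether carrying a chiral 2-phenylcyclohexyl group traps by inverse-demand hetero-Diels–Alder reaction, giving the cis acetal A3.
- For: three bonds form in one pot. C-3 arrives at the aldehyde oxidation level, so after hydrolysis the route to ring B matches the chosen one, and a ring C bromide allows a Heck coupling for ring D, which is shorter than the chosen endgame.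
- Against: the chirality comes from a stoichiometric auxiliary that must be prepared, carried and discarded. Facial control depends on the conformation of the enol ether approaching a quinone methide crowded by the neighbouring methoxy group. The same desymmetrised, tetrasubstituted salicylaldehyde has to be built, and a second equivalent of the Grignard reagent can add to the quinone methide.
- Comparison: Alternative 3 is stronger in bonds per step and in the ring D endgame. The chosen strategy offers catalytic chirality, purchased substrates and a stereo-determining step with direct precedent on the same substrate class.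

Key step: step 1

## Route

Remark on the chemistry: the sense of induction is assigned from the steric-shielding model of the (E)-iminium ion. By this model the (S)-configured catalyst directs the dione to the face that gives (S)-configured C-1; if the sense proved opposite, the (R)-catalyst would be used with no other change.

Step 1
Reactants: 1 methyl 3,5-dioxocyclohexane-1-carboxylate; 2 (E)-4-methoxycinnamaldehyde
Product: 4 methyl (4S)-2-hydroxy-4-(4-methoxyphenyl)-5-oxo-3,4,5,6,7,8-hexahydro-2H-chromene-7-carboxylate (lactol; epimers at C-2/C-7), via open-chain Michael adduct 3 (not isolated)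
Conditions: (S)-2-[diphenyl(trimethylsilyloxy)methyl]pyrrolidine (15 mol %), CH2Cl2, 0 °C
Reagents that add atoms: none
Why: This is an iminium-catalysed asymmetric Michael addition of a cyclic 1,3-dione to an enal, a known reaction type that gives 2-hydroxy-tetrahydrochromen-5-ones. The amine condenses with 2 to an (E)-configured s-trans iminium ion; the enol of 1, acidic enough to act as the proton shuttle, attacks the β-carbon through its only nucleophilic carbon (the CH2 between the two carbonyl groups), and hydrolysis of the resulting enamine frees the catalyst and gives 3. The enol oxygen of 3 then adds to the aldehyde carbon (6-exo-trig hemiacetalisation) and closes the dihydropyran ring of 4. C-1 (C-4 of the chromene) is set by the catalyst: its diphenyl(trimethylsilyloxy)methyl group covers one face of the iminium ion and the dione adds to the open face, which with the (S)-catalyst should give the (S)-centre. The step needs 1,4- rather than 1,2-addition (Knoevenagel condensation), C- rather than O-alkylation and a single addition; the soft stabilised enol, the bulk of the catalyst around the iminium carbon and the removal of the product aldehyde as the lactol should secure these. Lactol closure also shuts off retro-Michael erosion of the new centre. The ester-bearing carbon and the lactol carbon form as mixtures, which is harmless because both centres disappear later.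

Step 2
Reactants: 4 lactol
Product: 6 methyl (4S)-2,5-dihydroxy-4-(4-methoxyphenyl)-3,4-dihydro-2H-chromene-7-carboxylate (lactol; anomers), via methyl acetal 5 (not isolated)
Conditions: I2 (1.5 equiv), MeOH, 65 °C; concentrate; then 1 M HCl, THF, 40 °C
Reagents that add atoms: methanol, CO (its methoxy group is in 5 only); water, O (lactol oxygen of 6)
Why: Iodine–methanol aromatisation of a cyclohexane-1,3-dione enol ether (halogenation–dehydrohalogenation): the acid formed converts the lactol into acetal 5, iodination next to the ketone and loss of HI across the acidified ester-bearing carbon give a dienone that tautomerises to the phenol, and mild aqueous acid returns the lactol. The diarylmethine centre is not enolisable and should be untouched; any material that picks up a methyl ether on the phenol converges in step 3.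

Step 3
Reactants: 6 lactol-phenol
Product: 7 methyl 3,5-dimethoxy-4-[(1S)-1-(4-methoxyphenyl)-3-oxopropyl]benzoate
Conditions: MeI (4 equiv), K2CO3 (3 equiv), DMF, 0 °C to rt
Reagents that add atoms: iodomethane, CI
Why: Williamson O-methylation: under carbonate the lactol is in ring–chain equilibrium with the more stable phenoxide–aldehyde, so both ring C oxygens are alkylated as phenoxides and the chain is released as the free aldehyde. C-1 is β to the aldehyde and cannot epimerise by enolisation.

Step 4
Reactants: 8 4-bromo-3-methoxyphenol
Product: 9 (4-bromo-3-methoxyphenoxy)tri(propan-2-yl)silane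
Conditions: TIPSCl, imidazole, DMF, rt
Reagents that add atoms: chlorotri(propan-2-yl)silane, CC(C)[Si](Cl)(C(C)C)C(C)C
Why: Standard silylation of a phenol; the triisopropylsilyl ether is chosen because it tolerates arylmagnesium formation, trifluoroacetic acid, aluminium hydride and amide base, and leaves with fluoride at the end.

Step 5
Reactants: 9 aryl bromide; 7 aldehyde
Product: 11 methyl 4-[(1S)-3-hydroxy-3-{2-methoxy-4-[tri(propan-2-yl)silyloxy]phenyl}-1-(4-methoxyphenyl)propyl]-3,5-dimethoxybenzoate (both carbinol epimers), via arylmagnesium bromide 10 (not isolated)
Conditions: 9, Mg, cat. I2, THF, 45 °C; then 7 (10 in 1.2 equiv), THF, −78 to −30 °C; aq. NH4Cl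
Reagents that add atoms: magnesium, [Mg] (held in 10 only)
Why: Grignard addition to an aldehyde; at low temperature and near-stoichiometric loading the aldehyde should react far faster than the methyl benzoate, and the position of the bromine fixes the ring B pattern. The new carbinol centre forms unselectively and is removed in step 6.

Step 6
Reactants: 11 benzylic alcohol
Product: 12 methyl 3,5-dimethoxy-4-[(1S)-3-{2-methoxy-4-[tri(propan-2-yl)silyloxy]phenyl}-1-(4-methoxyphenyl)propyl]benzoate
Conditions: Et3SiH (3 equiv), CF3CO2H (5 equiv), CH2Cl2, −20 to 0 °C
Reagents that add atoms: none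
Why: Ionic hydrogenation (Kursanov–Parnes type) of a benzylic alcohol: ionisation is assisted by the ortho methoxy and para silyloxy groups of ring B and the cation is reduced by the silane. Ring C now has no free phenol to trap the cation, and C-1 is two bonds away and not involved.

Step 7
Reactants: 12 methyl ester
Product: 13 {3,5-dimethoxy-4-[(1S)-3-{2-methoxy-4-[tri(propan-2-yl)silyloxy]phenyl}-1-(4-methoxyphenyl)propyl]phenyl}methanol
Conditions: i-Bu2AlH (2.5 equiv), CH2Cl2, −78 to 0 °C; aq. KNaC4H4O6
Reagents that add atoms: none
Why: Aluminium hydride reduction of an aromatic ester to the benzylic alcohol; silyl and methyl aryl ethers are inert to it.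

Step 8
Reactants: 13 benzylic alcohol
Product: 14 3,5-dimethoxy-4-[(1S)-3-{2-methoxy-4-[tri(propan-2-yl)silyloxy]phenyl}-1-(4-methoxyphenyl)propyl]benzaldehyde
Conditions: Dess–Martin periodinane, NaHCO3, CH2Cl2, 0 °C to rt
Reagents that add atoms: none
Why: Dess–Martin oxidation of a primary benzylic alcohol stops at the aldehyde under buffered, non-acidic conditions that spare the silyl ether and the electron-rich rings.

Step 9
Reactants: 15 diethyl (4-hydroxybenzyl)phosphonate
Product: 16 diethyl {4-[tri(propan-2-yl)silyloxy]benzyl}phosphonate
Conditions: TIPSCl, imidazole, DMF, rt
Reagents that add atoms: chlorotri(propan-2-yl)silane, CC(C)[Si](Cl)(C(C)C)C(C)C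
Why: Phenol silylation, so that the phosphonate carbanion is not deactivated by a phenoxide and both phenols of the product carry the same removable group.

Step 10
Reactants: 14 aldehyde; 16 phosphonate
Product: 17 bis[tri(propan-2-yl)silyl] ether of the target, (S,E)-configured
Conditions: 16, KN(SiMe3)2, THF, −78 °C; then 14, −78 °C to rt
Reagents that add atoms: none
Why: Horner–Wadsworth–Emmons olefination of a non-enolisable aromatic aldehyde with a benzylic phosphonate carbanion; reversible addition and syn elimination should deliver the (E)-stilbene. The non-nucleophilic amide base should leave the aryl silyl ethers and the doubly benzylic C-1–H alone.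

Step 11
Reactants: 17 bis-silyl ether
Product: 18 4-[(3S)-3-{4-[(E)-2-(4-hydroxyphenyl)ethenyl]-2,6-dimethoxyphenyl}-3-(4-methoxyphenyl)propyl]-3-methoxyphenol (target)
Conditions: Bu4NF (2.4 equiv), AcOH (2.4 equiv), THF, 0 °C to rt, in the dark
Reagents that add atoms: none
Why: Fluoride-induced cleavage of both aryl silyl ethers; the acetic acid buffer avoids free phenoxides and the exclusion of light guards the (E)-stilbene against isomerisation.

## Compound list

1 | methyl 3,5-dioxocyclohexane-1-carboxylate | COC(=O)C1CC(=O)CC(=O)C1 | starting material
2 | (E)-4-methoxycinnamaldehyde | COc1ccc(/C=C/C=O)cc1 | starting material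
3 | methyl 3-hydroxy-4-[(1S)-1-(4-methoxyphenyl)-3-oxopropyl]-5-oxocyclohex-3-ene-1-carboxylate (enol form of the open Michael adduct) | COc1ccc(cc1)[C@H](CC=O)C1=C(O)CC(CC1=O)C(=O)OC | intermediate (not isolated)
4 | methyl (4S)-2-hydroxy-4-(4-methoxyphenyl)-5-oxo-3,4,5,6,7,8-hexahydro-2H-chromene-7-carboxylate | COc1ccc(cc1)[C@H](CC(O)O2)C1=C2CC(CC1=O)C(=O)OC | intermediate
5 | methyl (4S)-5-hydroxy-2-methoxy-4-(4-methoxyphenyl)-3,4-dihydro-2H-chromene-7-carboxylate | COc1ccc(cc1)[C@H](CC(OC)O2)c1c2cc(cc1O)C(=O)OC | intermediate (not isolated)
6 | methyl (4S)-2,5-dihydroxy-4-(4-methoxyphenyl)-3,4-dihydro-2H-chromene-7-carboxylate | COc1ccc(cc1)[C@H](CC(O)O2)c1c2cc(cc1O)C(=O)OC | intermediate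
7 | methyl 3,5-dimethoxy-4-[(1S)-1-(4-methoxyphenyl)-3-oxopropyl]benzoate | COc1ccc(cc1)[C@H](CC=O)c1c(OC)cc(cc1OC)C(=O)OC | intermediate
8 | 4-bromo-3-methoxyphenol | COc1cc(O)ccc1Br | starting material
9 | (4-bromo-3-methoxyphenoxy)tri(propan-2-yl)silane | COc1cc(O[Si](C(C)C)(C(C)C)C(C)C)ccc1Br | intermediate
10 | {2-methoxy-4-[tri(propan-2-yl)silyloxy]phenyl}magnesium bromide | COc1cc(O[Si](C(C)C)(C(C)C)C(C)C)ccc1[Mg]Br | intermediate (not isolated)
11 | methyl 4-[(1S)-3-hydroxy-3-{2-methoxy-4-[tri(propan-2-yl)silyloxy]phenyl}-1-(4-methoxyphenyl)propyl]-3,5-dimethoxybenzoate (carbinol epimers) | COc1ccc(cc1)[C@H](CC(O)c2ccc(O[Si](C(C)C)(C(C)C)C(C)C)cc2OC)c3c(OC)cc(cc3OC)C(=O)OC | intermediate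
12 | methyl 3,5-dimethoxy-4-[(1S)-3-{2-methoxy-4-[tri(propan-2-yl)silyloxy]phenyl}-1-(4-methoxyphenyl)propyl]benzoate | COc1ccc(cc1)[C@H](CCc2ccc(O[Si](C(C)C)(C(C)C)C(C)C)cc2OC)c3c(OC)cc(cc3OC)C(=O)OC | intermediate
13 | {3,5-dimethoxy-4-[(1S)-3-{2-methoxy-4-[tri(propan-2-yl)silyloxy]phenyl}-1-(4-methoxyphenyl)propyl]phenyl}methanol | COc1ccc(cc1)[C@H](CCc2ccc(O[Si](C(C)C)(C(C)C)C(C)C)cc2OC)c3c(OC)cc(CO)cc3OC | intermediate
14 | 3,5-dimethoxy-4-[(1S)-3-{2-methoxy-4-[tri(propan-2-yl)silyloxy]phenyl}-1-(4-methoxyphenyl)propyl]benzaldehyde | COc1ccc(cc1)[C@H](CCc2ccc(O[Si](C(C)C)(C(C)C)C(C)C)cc2OC)c3c(OC)cc(C=O)cc3OC | intermediate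
15 | diethyl (4-hydroxybenzyl)phosphonate | CCOP(=O)(Cc1ccc(O)cc1)OCC | starting material
16 | diethyl {4-[tri(propan-2-yl)silyloxy]benzyl}phosphonate | CCOP(=O)(Cc1ccc(O[Si](C(C)C)(C(C)C)C(C)C)cc1)OCC | intermediate
17 | {4-[(E)-2-{3,5-dimethoxy-4-[(1S)-3-{2-methoxy-4-[tri(propan-2-yl)silyloxy]phenyl}-1-(4-methoxyphenyl)propyl]phenyl}ethenyl]phenoxy}tri(propan-2-yl)silane | COc1ccc(cc1)[C@H](CCc2ccc(O[Si](C(C)C)(C(C)C)C(C)C)cc2OC)c3c(OC)cc(/C=C/c4ccc(O[Si](C(C)C)(C(C)C)C(C)C)cc4)cc3OC | intermediate
18 | 4-[(3S)-3-{4-[(E)-2-(4-hydroxyphenyl)ethenyl]-2,6-dimethoxyphenyl}-3-(4-methoxyphenyl)propyl]-3-methoxyphenol | COc1ccc(cc1)[C@H](CCc2ccc(O)cc2OC)c3c(OC)cc(/C=C/c4ccc(O)cc4)cc3OC | target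

## Step count and least certain steps

Total: 11 steps. Longest linear sequence: 9 steps (steps 1, 2, 3, 5, 6, 7, 8, 10, 11); steps 4 and 9 prepare the two side fragments.

**Step 1 (key step).** The likely failures are: erosion of enantioselectivity by an uncatalysed or general-base background addition, or by retro-Michael and re-addition before the lactol closes; diversion of the enal into 1,2-condensation (Knoevenagel, then electrocyclisation); and slow iminium formation from the electron-rich enal. Fallback: replace asymmetric catalysis by a racemic synthesis and a separation of enantiomers. It sets out from 1 and 2 and returns at 7. With pyrrolidine and acetic acid as catalyst, 1 and 2 give the racemic open-chain adduct F1, which closes to the racemic lactol F2. Iodine in methanol then gives the racemic methyl acetal F3, aqueous acid the racemic lactol-phenol F4, and iodomethane with K2CO3 the racemic aldehyde F5. Preparative chromatography of F5 on a chiral stationary phase gives 7, and the other enantiomer is discarded.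

**Step 2.** Iodination may occur at the carbon between the two ring oxygens or on the activated arene once formed, dehydrohalogenation may stall, or the lactol may dehydrate under acid to an enol ether that is then halogenated. Fallback: a selenoxide elimination in place of halogenation, from 4 back to 5. Compound 4 is converted with methanol and pyridinium p-toluenesulfonate into the methyl acetal F6. LiN(i-Pr)2 then PhSeCl at −78 °C give the α-selenide F7 (a regioisomer selenated next to the ester would converge). H2O2 then causes syn elimination and tautomerisation to 5, which is hydrolysed to 6 as in the second stage of step 2.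

**Step 3.** The lactol hydroxyl may be alkylated in competition with ring opening, giving a mixed acetal instead of the aldehyde, and the freed aldehyde may undergo aldol self-condensation under carbonate. Fallback: change the order so that no aldehyde is ever exposed to base, from 6 back to 12. Lactol 6 is treated with an excess (about 3.5 equiv) of 10, which deprotonates both hydroxyls, opens the lactol and adds to the aldehyde to give the triol F8. Et3SiH and CF3CO2H reduce the benzylic alcohol to the diphenol F9; reversible ring closure by the neighbouring phenol drains to the same product under these conditions. Iodomethane with K2CO3 then methylates both ring C phenols of F9 to give 12.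

**Step 5.** The arylmagnesium may attack the methyl ester, may deprotonate the aldehyde α-carbon and so return 7 on work-up, or may form sluggishly with homocoupling. Fallback: form the C-3–ring B bond by cross-electrophile coupling, from 7 back to 12, which also bypasses step 6. NaBH4 reduces 7 to the primary alcohol F10. I2, PPh3 and imidazole give the iodide F11. Nickel-catalysed reductive coupling of F11 with aryl bromide 9 (NiBr2(MeOCH2CH2OMe), 4,4'-di-tert-butyl-2,2'-bipyridine, Zn, N,N-dimethylacetamide, 60 °C) gives 12; these conditions tolerate the ester.

**Step 6.** The benzylic cation may be captured by an electron-rich ring (intermolecular Friedel–Crafts alkylation, or indane closure onto ring A) faster than hydride transfer, or the silyl ether may be lost to the acid. Fallback: hydrogenolysis in place of a free cation, from 11 back to 12. Ac2O, pyridine and 4-(dimethylamino)pyridine give the benzylic acetate F12, and H2 over Pd/C in ethyl acetate cleaves the benzylic C–O bond to give 12; no alkene is present at this stage.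

## Further compounds

F1 | step 1 | methyl 3-hydroxy-4-[1-(4-methoxyphenyl)-3-oxopropyl]-5-oxocyclohex-3-ene-1-carboxylate (racemic) | COc1ccc(cc1)C(CC=O)C1=C(O)CC(CC1=O)C(=O)OC
F2 | step 1 | methyl 2-hydroxy-4-(4-methoxyphenyl)-5-oxo-3,4,5,6,7,8-hexahydro-2H-chromene-7-carboxylate (racemic) | COc1ccc(cc1)C(CC(O)O2)C1=C2CC(CC1=O)C(=O)OC
F3 | step 1 | methyl 5-hydroxy-2-methoxy-4-(4-methoxyphenyl)-3,4-dihydro-2H-chromene-7-carboxylate (racemic) | COc1ccc(cc1)C(CC(OC)O2)c1c2cc(cc1O)C(=O)OC
F4 | step 1 | methyl 2,5-dihydroxy-4-(4-methoxyphenyl)-3,4-dihydro-2H-chromene-7-carboxylate (racemic) | COc1ccc(cc1)C(CC(O)O2)c1c2cc(cc1O)C(=O)OC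
F5 | step 1 | methyl 3,5-dimethoxy-4-[1-(4-methoxyphenyl)-3-oxopropyl]benzoate (racemic) | COc1ccc(cc1)C(CC=O)c1c(OC)cc(cc1OC)C(=O)OC
F6 | step 2 | methyl (4S)-2-methoxy-4-(4-methoxyphenyl)-5-oxo-3,4,5,6,7,8-hexahydro-2H-chromene-7-carboxylate | COc1ccc(cc1)[C@H](CC(OC)O2)C1=C2CC(CC1=O)C(=O)OC
F7 | step 2 | methyl (4S)-2-methoxy-4-(4-methoxyphenyl)-5-oxo-6-(phenylselanyl)-3,4,5,6,7,8-hexahydro-2H-chromene-7-carboxylate | COc1ccc(cc1)[C@H](CC(OC)O2)C1=C2CC(C(C1=O)[Se]c1ccccc1)C(=O)OC
F8 | step 3 | methyl 3,5-dihydroxy-4-[(1S)-3-hydroxy-3-{2-methoxy-4-[tri(propan-2-yl)silyloxy]phenyl}-1-(4-methoxyphenyl)propyl]benzoate | COc1ccc(cc1)[C@H](CC(O)c2ccc(O[Si](C(C)C)(C(C)C)C(C)C)cc2OC)c3c(O)cc(cc3O)C(=O)OC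
F9 | step 3 | methyl 3,5-dihydroxy-4-[(1S)-3-{2-methoxy-4-[tri(propan-2-yl)silyloxy]phenyl}-1-(4-methoxyphenyl)propyl]benzoate | COc1ccc(cc1)[C@H](CCc2ccc(O[Si](C(C)C)(C(C)C)C(C)C)cc2OC)c3c(O)cc(cc3O)C(=O)OC
F10 | step 5 | methyl 4-[(1S)-3-hydroxy-1-(4-methoxyphenyl)propyl]-3,5-dimethoxybenzoate | COc1ccc(cc1)[C@H](CCO)c1c(OC)cc(cc1OC)C(=O)OC
F11 | step 5 | methyl 4-[(1S)-3-iodo-1-(4-methoxyphenyl)propyl]-3,5-dimethoxybenzoate | COc1ccc(cc1)[C@H](CCI)c1c(OC)cc(cc1OC)C(=O)OC
F12 | step 6 | methyl 4-[(1S)-3-acetoxy-3-{2-methoxy-4-[tri(propan-2-yl)silyloxy]phenyl}-1-(4-methoxyphenyl)propyl]-3,5-dimethoxybenzoate | COc1ccc(cc1)[C@H](CC(OC(C)=O)c2ccc(O[Si](C(C)C)(C(C)C)C(C)C)cc2OC)c3c(OC)cc(cc3OC)C(=O)OC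
A1 | alternative 1 | methyl (4S)-4-(4-bromo-2,6-dimethoxyphenyl)-2-{2-methoxy-4-[tri(propan-2-yl)silyloxy]phenyl}-4-(4-methoxyphenyl)butanoate (C-2 epimers) | COc1ccc(cc1)[C@H](CC(C(=O)OC)c1ccc(O[Si](C(C)C)(C(C)C)C(C)C)cc1OC)c1c(OC)cc(Br)cc1OC
A2 | alternative 2 | 2-[(2R,4S)-7-bromo-5-methoxy-4-(4-methoxyphenyl)-3,4-dihydro-2H-chromen-2-yl]-5-[tri(propan-2-yl)silyloxy]phenol | COc1ccc(cc1)[C@@H]1C[C@@H](Oc2cc(Br)cc(OC)c12)c1ccc(O[Si](C(C)C)(C(C)C)C(C)C)cc1O
A3 | alternative 3 | (2R,4S)-7-bromo-5-methoxy-4-(4-methoxyphenyl)-2-{[(1S,2R)-2-phenylcyclohexyl]oxy}-3,4-dihydro-2H-chromene | COc1ccc(cc1)[C@@H]1C[C@H](O[C@H]2CCCC[C@@H]2c2ccccc2)Oc2cc(Br)cc(OC)c12
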